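**Retrosynthetic overview**

1. Target ⇒ sp2–sp3 Suzuki coupling of a 5-bromo-dihydrobenzofuran core with the 9-BBN adduct of allyl ferulate; chain and ester arrive together, so the two primary alcohols never compete.
2. Bromo core ⇒ trans methyl 2-aryl-5-bromo-2,3-dihydrobenzofuran-3-carboxylate (hydride reduction, acetate cleaved in the same pot).
3. Key disconnection C3–C3a: that ester ⇒ a (2R)-flavanone; trivalent iodine turns C3 of the flavanone into an α-carbonyl cation equivalent and the ring A carbon shifts from C4 to C3, setting C3 trans to C2.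
4. Flavanone ⇒ 6-bromo-8-methoxychromone + arylboronic acid (Pd-catalysed asymmetric conjugate addition sets C2); chromone ⇒ brominated 2'-hydroxy-3'-methoxyacetophenone + amide acetal.
5. Ring order: both benzene rings are bought; the pyranone ring is closed first and then contracted to the dihydrofuran ring.

Assumption: (4-acetoxy-3-methoxyphenyl)boronic acid is bought as such, and the (S)-ligand in step 3 gives the (2R)-flavanone (inferred by analogy with its additions to cyclic enones, not verified); if the measured sign is opposite, the (R)-ligand is used.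

**Route**

Step 1
Reactants: 1 1-(2-hydroxy-3-methoxyphenyl)ethan-1-one
Product: 2 1-(5-bromo-2-hydroxy-3-methoxyphenyl)ethan-1-one
Conditions: NBS (1.05 equiv), MeCN, 0 °C to rt
Reagents that add atoms: N-bromosuccinimide, O=C1CCC(=O)N1Br
Why: Electrophilic aromatic bromination; the phenol directs to its only free activated position, C5 (para to OH, both ortho sites substituted), and NBS in MeCN brominates the ring rather than the acetyl CH3; no stereocentre.

Step 2
Reactants: 2 1-(5-bromo-2-hydroxy-3-methoxyphenyl)ethan-1-one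
Product: 4 6-bromo-8-methoxy-4H-chromen-4-one, via enaminone 3 (not isolated)
Conditions: Me2NCH(OMe)2 (2 equiv), toluene, 100 °C; then conc. HCl, CH2Cl2, 40 °C
Reagents that add atoms: N,N-dimethylformamide dimethyl acetal, COC(OC)N(C)C
Why: Enaminone route to chromones; the methyl ketone condenses with the amide acetal to the β-(dimethylamino)enone 3, and acid brings about intramolecular oxa-Michael addition of the phenol and loss of Me2NH to close the pyranone ring; no stereocentre.

Step 3
Reactants: 4 6-bromo-8-methoxy-4H-chromen-4-one; 5 (4-acetoxy-3-methoxyphenyl)boronic acid (2 equiv)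
Product: 6 4-[(2R)-6-bromo-8-methoxy-4-oxo-3,4-dihydro-2H-chromen-2-yl]-2-methoxyphenyl acetate
Conditions: Pd(OCOCF3)2 (5 mol %), (S)-t-BuPyOx (6 mol %), NH4PF6 (30 mol %), H2O (5 equiv), ClCH2CH2Cl, 60 °C
Reagents that add atoms: none
Why: Asymmetric conjugate addition of an arylboronic acid (Hayashi–Miyaura-type 1,4-addition with a cationic divalent palladium/pyridine-oxazoline catalyst); the aryl–Pd species adds to C2 on the enone face left open by the tert-butyl group of the ligand to set C2 as R, the base-free medium keeps the flavanone closed and the acetate intact, and because palladium stays divalent the C–Br bond is not touched (one crystallisation if ee is below 98%).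

Step 4
Reactants: 6 4-[(2R)-6-bromo-8-methoxy-4-oxo-3,4-dihydro-2H-chromen-2-yl]-2-methoxyphenyl acetate
Product: 9 methyl (2R,3R)-2-(4-acetoxy-3-methoxyphenyl)-5-bromo-7-methoxy-2,3-dihydro-1-benzofuran-3-carboxylate, via enol ether 7 (not isolated), via iodanyl ketal 8 (not isolated)
Conditions: PhI(OAc)2 (1.2 equiv), H2SO4 (1 equiv), HC(OMe)3, 0 °C to rt; aq. NaHCO3 work-up
Reagents that add atoms: trimethyl orthoformate, COC(OC)OC; water, O
Why: Hypervalent-iodine oxidative 1,2-aryl shift (ring contraction of a flavanone); acid and orthoformate give enol ether 7, PhI(OAc)2 attacks C3 anti to the C2 aryl group to give 8 in which C3 is an α-carbonyl cation (enolonium) equivalent, the equatorial C3–I bond lies antiperiplanar to the C4–C4a ring bond so the ring A carbon migrates from C4 to C3 with inversion as PhI leaves, and hydrolysis of the dimethoxycarbenium ion gives the methyl ester with C2 untouched and the new C3 centre trans to it (2R,3R).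

Step 5
Reactants: 9 methyl (2R,3R)-2-(4-acetoxy-3-methoxyphenyl)-5-bromo-7-methoxy-2,3-dihydro-1-benzofuran-3-carboxylate
Product: 10 4-[(2R,3S)-5-bromo-3-(hydroxymethyl)-7-methoxy-2,3-dihydro-1-benzofuran-2-yl]-2-methoxyphenol
Conditions: LiAlH4 (3 equiv), THF, 0 °C, 1 h; then H2O, sat. aq. NH4Cl
Reagents that add atoms: none
Why: Hydride reduction; LiAlH4 reduces the methyl ester to the primary alcohol and cleaves the aryl acetate in the same operation, the aryl bromide and the benzylic aryl ether are inert at 0 °C, and fast reduction outruns base-induced epimerisation at C3, so both centres are kept (C3 becomes S only through a change in CIP priorities).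

Step 6
Reactants: 11 (E)-ferulic acid; 12 allyl bromide (1.1 equiv)
Product: 13 prop-2-en-1-yl (E)-3-(4-hydroxy-3-methoxyphenyl)prop-2-enoate (allyl ferulate)
Conditions: KHCO3 (1.1 equiv), DMF, rt to 40 °C
Reagents that add atoms: none
Why: Chemoselective carboxylate O-alkylation (SN2); KHCO3 deprotonates only the carboxylic acid (pKa about 4.5) and not the phenol (pKa about 10), so allyl bromide gives the ester and no aryl ether, and the E alkene is unchanged.

Step 7
Reactants: 13 allyl ferulate (1.5 equiv); 10 4-[(2R,3S)-5-bromo-3-(hydroxymethyl)-7-methoxy-2,3-dihydro-1-benzofuran-2-yl]-2-methoxyphenol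
Product: 15 3-[(2R,3S)-3-(hydroxymethyl)-2-(4-hydroxy-3-methoxyphenyl)-7-methoxy-2,3-dihydro-1-benzofuran-5-yl]propyl (E)-3-(4-hydroxy-3-methoxyphenyl)prop-2-enoate (CNP0149450.1), via alkylborane 14 (not isolated)
Conditions: 13, 9-BBN (3.3 equiv), THF, 0 °C to rt; then 10, Pd(OAc)2 (5 mol %), SPhos (10 mol %), aq. K3PO4 (3 equiv), THF, 60 °C
Reagents that add atoms: none
Why: Hydroboration followed by B-alkyl Suzuki–Miyaura coupling; 9-BBN adds anti-Markovnikov only to the terminal allyl alkene (cinnamate alkene and ester are left) and masks the phenol as a borinate, and the primary alkyl–boron bond then couples with the aryl bromide under aqueous phosphate conditions that tolerate the free phenol and alcohol of 10 and the ester, so neither stereocentre is touched.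

**Compound list**

1 | 1-(2-hydroxy-3-methoxyphenyl)ethan-1-one | CC(=O)c1cccc(OC)c1O | starting material
2 | 1-(5-bromo-2-hydroxy-3-methoxyphenyl)ethan-1-one | CC(=O)c1cc(Br)cc(OC)c1O | intermediate
3 | (E)-1-(5-bromo-2-hydroxy-3-methoxyphenyl)-3-(dimethylamino)prop-2-en-1-one (not isolated) | CN(C)/C=C/C(=O)c1cc(Br)cc(OC)c1O | intermediate
4 | 6-bromo-8-methoxy-4H-chromen-4-one | COc1cc(Br)cc2c(=O)ccoc12 | intermediate
5 | (4-acetoxy-3-methoxyphenyl)boronic acid | CC(=O)Oc1ccc(B(O)O)cc1OC | starting material
6 | 4-[(2R)-6-bromo-8-methoxy-4-oxo-3,4-dihydro-2H-chromen-2-yl]-2-methoxyphenyl acetate | O=C1C[C@H](c2ccc(OC(C)=O)c(OC)c2)Oc2c(OC)cc(Br)cc21 | intermediate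
7 | 4-[(2R)-6-bromo-4,8-dimethoxy-2H-chromen-2-yl]-2-methoxyphenyl acetate (not isolated) | COC1=C[C@H](c2ccc(OC(C)=O)c(OC)c2)Oc2c(OC)cc(Br)cc21 | intermediate
8 | 4-[(2S,3S)-3-[acetoxy(phenyl)iodanyl]-6-bromo-4,4,8-trimethoxy-3,4-dihydro-2H-chromen-2-yl]-2-methoxyphenyl acetate (iodanyl trans to aryl; C2 arranged as in 6, label changed by CIP priority only; not isolated) | COC1(OC)[C@@H](I(OC(C)=O)c2ccccc2)[C@H](c2ccc(OC(C)=O)c(OC)c2)Oc2c(OC)cc(Br)cc21 | intermediate
9 | methyl (2R,3R)-2-(4-acetoxy-3-methoxyphenyl)-5-bromo-7-methoxy-2,3-dihydro-1-benzofuran-3-carboxylate (trans) | Brc1cc(OC)c2c(c1)[C@@H](C(=O)OC)[C@H](c1ccc(OC(C)=O)c(OC)c1)O2 | intermediate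
10 | 4-[(2R,3S)-5-bromo-3-(hydroxymethyl)-7-methoxy-2,3-dihydro-1-benzofuran-2-yl]-2-methoxyphenol (trans) | Brc1cc(OC)c2c(c1)[C@@H](CO)[C@H](c1ccc(O)c(OC)c1)O2 | intermediate
11 | (E)-ferulic acid | COc1cc(/C=C/C(=O)O)ccc1O | starting material
12 | allyl bromide | C=CCBr | starting material
13 | allyl (E)-ferulate | COc1cc(/C=C/C(=O)OCC=C)ccc1O | intermediate
14 | 3-(9-borabicyclo[3.3.1]nonan-9-yl)propyl (E)-3-[4-(9-borabicyclo[3.3.1]nonan-9-yloxy)-3-methoxyphenyl]prop-2-enoate (not isolated) | COc1cc(/C=C/C(=O)OCCCB2C3CCCC2CCC3)ccc1OB1C2CCCC1CCC2 | intermediate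
15 | 3-[(2R,3S)-3-(hydroxymethyl)-2-(4-hydroxy-3-methoxyphenyl)-7-methoxy-2,3-dihydro-1-benzofuran-5-yl]propyl (E)-3-(4-hydroxy-3-methoxyphenyl)prop-2-enoate | COc1cc(/C=C/C(=O)OCCCc2cc(OC)c3c(c2)[C@@H](CO)[C@H](c2ccc(O)c(OC)c2)O3)ccc1O | target

**Summary**

Total steps: 7. Longest linear sequence: 6 (1 → 2 → 4 → 6 → 9 → 10 → 15; step 6 is a one-step side branch).

**Steps most likely to fail, with fallbacks**

Most at risk is step 4. Dehydrogenation to the flavone, a 2,3-shift of ring B to an isoflavone, or loss of the acetate followed by phenol oxidation can compete with the ring contraction. The fallback sets out from 6 and comes back at 9, making the same C3–aryl bond by a Wolff ring contraction. Enolisation of 6 with LiN(SiMe3)2 at −78 °C and acylation with CF3CO2CH2CF3 give the 3-trifluoroacetyl flavanone F1. Detrifluoroacetylative diazo transfer with MsN3/Et3N in MeCN gives the 3-diazoflavanone F2. Irradiation (365 nm) in MeOH expels N2, the ring A carbon migrates to the carbene carbon, and methanol traps the ketene to give 9 together with its cis epimer F3. The cis epimer F3 is equilibrated to trans 9 with catalytic DBU in toluene.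

Second is step 3. The bromo-methoxy chromone may give low ee or yield, or traces of zerovalent palladium may attack the C–Br bond. The fallback sets out from 2 and comes back at 6. BF3·OEt2-mediated Claisen–Schmidt condensation of 2 with bought 4-formyl-2-methoxyphenyl acetate (CC(=O)Oc1ccc(C=O)cc1OC) in dioxane gives the 2'-hydroxychalcone F4. TFA in CH2Cl2 closes it by oxa-Michael addition to the racemic flavanone F5. Kinetic resolution by asymmetric transfer hydrogenation with RuCl(p-cymene)[(S,S)-TsDPEN] in HCO2H/Et3N, stopped near 55% conversion, reduces the (S)-ketone to the cis-flavan-4-ol F6 and leaves (R)-6, separated by chromatography.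

Third is step 7. Oxidative addition into the electron-rich aryl bromide may be slow, and the ferulate ester may be lost to base or to the borane. The fallback sets out from 10 and comes back at 15, forming the C–C bond first with a robust borane and the ester afterwards. Allyl alcohol (C=CCO) and 9-BBN (2.2 equiv) give the bis-boron adduct F7, which is coupled with 10 under the step 7 palladium conditions to the diol F8. Mitsunobu esterification of F8 with ferulic acid 11 (1.0 equiv; PPh3, DIAD, THF, −20 °C) then gives 15. It acylates the unbranched chain alcohol in preference to the β-branched C3–CH2OH (SN2 at an n-alkyl versus an isobutyl-type carbon), and the acid reacts ahead of the phenols.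

Further compounds
F1 | step 4 | 4-[(2R)-6-bromo-8-methoxy-4-oxo-3-(trifluoroacetyl)-3,4-dihydro-2H-chromen-2-yl]-2-methoxyphenyl acetate (C3 enolised, not defined) | O=C1C(C(=O)C(F)(F)F)[C@H](c2ccc(OC(C)=O)c(OC)c2)Oc2c(OC)cc(Br)cc21
F2 | step 4 | 4-[(2S)-6-bromo-3-diazo-8-methoxy-4-oxo-3,4-dihydro-2H-chromen-2-yl]-2-methoxyphenyl acetate (C2 arranged as in 6, label changed by CIP priority only) | O=C1C(=[N+]=[N-])[C@H](c2ccc(OC(C)=O)c(OC)c2)Oc2c(OC)cc(Br)cc21
F3 | step 4 | methyl (2R,3S)-2-(4-acetoxy-3-methoxyphenyl)-5-bromo-7-methoxy-2,3-dihydro-1-benzofuran-3-carboxylate (cis epimer of 9) | Brc1cc(OC)c2c(c1)[C@H](C(=O)OC)[C@H](c1ccc(OC(C)=O)c(OC)c1)O2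
F4 | step 3 | 4-[(E)-3-(5-bromo-2-hydroxy-3-methoxyphenyl)-3-oxoprop-1-en-1-yl]-2-methoxyphenyl acetate | CC(=O)Oc1ccc(/C=C/C(=O)c2cc(Br)cc(OC)c2O)cc1OC
F5 | step 3 | racemic 4-(6-bromo-8-methoxy-4-oxo-3,4-dihydro-2H-chromen-2-yl)-2-methoxyphenyl acetate | O=C1CC(c2ccc(OC(C)=O)c(OC)c2)Oc2c(OC)cc(Br)cc21
F6 | step 3 | 4-[(2S,4S)-6-bromo-4-hydroxy-8-methoxy-3,4-dihydro-2H-chromen-2-yl]-2-methoxyphenyl acetate (cis) | O[C@H]1C[C@@H](c2ccc(OC(C)=O)c(OC)c2)Oc2c(OC)cc(Br)cc21
F7 | step 7 | 9-[3-(9-borabicyclo[3.3.1]nonan-9-yloxy)propyl]-9-borabicyclo[3.3.1]nonane | C(CCOB1C2CCCC1CCC2)B1C2CCCC1CCC2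
F8 | step 7 | 4-[(2R,3S)-3-(hydroxymethyl)-5-(3-hydroxypropyl)-7-methoxy-2,3-dihydro-1-benzofuran-2-yl]-2-methoxyphenol | OCCCc1cc(OC)c2c(c1)[C@@H](CO)[C@H](c1ccc(O)c(OC)c1)O2
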